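**Retrosynthetic overview** (dihydronaphthalene numbering: C1 bears the pendant aryl ring A, C2 is the sp3 methyl-bearing carbon, C3=C4 is the styrene bond, ring B is the fused arene C4a–C8a)
1. Target ⇐ its bis(triisopropylsilyl) ether ⇐ an acyclic, achiral precursor by a single C–C disconnection, C2–C3.
2. Key event: a (Z)-vinyllithium at C3 (from a vinyl iodide) adds to C2 of a 1,1-diarylpropene held ortho on ring B; lithium ends on C1 and is replaced by H. The ring, the position of C3=C4 and both stereocentres arise in this one operation.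
3. Enabling feature: C1 is bonded to two arenes (ring A and C8a of ring B), so a C1=C2 alkene accepts a carbon nucleophile only at C2, with the charge on doubly benzylic C1. C1 and C4 sit on adjacent ring-B carbons (C8a, C4a), so this attack closes exactly the six-membered ring.
4. Precursor ⇐ aryl aldehyde (C4 = CHO, Z-selective iodo-olefination) ⇐ Suzuki coupling of silylated 2-bromosyringaldehyde (ring B, C8a–Br) with a geometrically defined 1-arylprop-1-enylboronate (ring A, C1, C2 and its methyl) made from propiosyringone.
5. Ring order: rings A and B are bought as arenes; the only ring made is the carbocycle C1–C2–C3–C4–C4a–C8a, last, in step 8.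

Key step: step 8

Assumption: 1-(4-hydroxy-3,5-dimethoxyphenyl)propan-1-one is taken as commercially available; the sense of induction of sparteine in step 8 cannot be predicted with confidence, and the enantiomer found to give the (1S,2S) series is meant.

**Route**

Step 1
Reactants: 1 syringaldehyde (4-hydroxy-3,5-dimethoxybenzaldehyde)
Product: 2 3,5-dimethoxy-4-(triisopropylsilyloxy)benzaldehyde
Conditions: i-Pr3SiOTf, 2,6-lutidine, CH2Cl2, 0 °C to rt
Reagents that add atoms: triisopropylsilyl trifluoromethanesulfonate, CC(C)[Si](OS(=O)(=O)C(F)(F)F)(C(C)C)C(C)C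
Why: O-silylation of a hindered phenol with a silyl triflate; the bulky silyl ether should survive the later base, cross-coupling and organolithium steps and is removed by fluoride at the end.

Step 2
Reactants: 2 3,5-dimethoxy-4-(triisopropylsilyloxy)benzaldehyde
Product: 3 2-bromo-3,5-dimethoxy-4-(triisopropylsilyloxy)benzaldehyde
Conditions: N-bromosuccinimide, MeCN, rt
Reagents that add atoms: N-bromosuccinimide, O=C1CCC(=O)N1Br
Why: electrophilic aromatic bromination; the two positions ortho to the formyl group are equivalent, are the only free ring positions, and each is ortho and para to a methoxy group.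

Step 3
Reactants: 4 propiosyringone (1-(4-hydroxy-3,5-dimethoxyphenyl)propan-1-one)
Product: 5 1-[3,5-dimethoxy-4-(triisopropylsilyloxy)phenyl]propan-1-one
Conditions: i-Pr3SiOTf, 2,6-lutidine, CH2Cl2, 0 °C to rt
Reagents that add atoms: triisopropylsilyl trifluoromethanesulfonate, CC(C)[Si](OS(=O)(=O)C(F)(F)F)(C(C)C)C(C)C
Why: O-silylation of the phenol as in step 1, so that ketone enolisation in the next step is the only acid–base event.

Step 4
Reactants: 5 1-[3,5-dimethoxy-4-(triisopropylsilyloxy)phenyl]propan-1-one
Product: 7 (Z)-1-[3,5-dimethoxy-4-(triisopropylsilyloxy)phenyl]prop-1-en-1-yl trifluoromethanesulfonate (triflate oxygen cis to the methyl group), via lithium enolate 6 (not isolated)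
Conditions: LiN(SiMe3)2, THF, −78 °C; then PhNTf2, −78 °C to rt
Reagents that add atoms: N-phenylbis(trifluoromethanesulfonimide), O=S(=O)(N(c1ccccc1)S(=O)(=O)C(F)(F)F)C(F)(F)F
Why: kinetic deprotonation of an aryl ethyl ketone should give the (Z)-enolate (methyl cis to oxygen, which avoids allylic strain with the arene), and O-triflation traps this geometry; enol triflate formation.

Step 5
Reactants: 7 (Z)-1-[3,5-dimethoxy-4-(triisopropylsilyloxy)phenyl]prop-1-en-1-yl trifluoromethanesulfonate
Product: 8 2-[(E)-1-[3,5-dimethoxy-4-(triisopropylsilyloxy)phenyl]prop-1-en-1-yl]-4,4,5,5-tetramethyl-1,3,2-dioxaborolane (boron cis to the methyl group)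
Conditions: B2pin2, PdCl2(PPh3)2, PPh3, KOPh, toluene, 50 °C
Reagents that add atoms: bis(pinacolato)diboron, CC1(C)OB(OC1(C)C)B1OC(C)(C)C(C)(C)O1
Why: Miyaura borylation of an alkenyl triflate, which proceeds with retention of alkene geometry; the weak phenoxide base is used so that the product boronate does not couple with unreacted triflate.

Step 6
Reactants: 3 2-bromo-3,5-dimethoxy-4-(triisopropylsilyloxy)benzaldehyde; 8 the (E)-alkenylboronate from step 5
Product: 9 2-[(Z)-1-[3,5-dimethoxy-4-(triisopropylsilyloxy)phenyl]prop-1-en-1-yl]-3,5-dimethoxy-4-(triisopropylsilyloxy)benzaldehyde (propenyl methyl cis to the benzaldehyde ring)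
Conditions: Pd(OAc)2, SPhos, K3PO4, toluene–H2O, 90 °C
Reagents that add atoms: none
Why: Suzuki–Miyaura coupling with retention of alkene geometry; the electron-rich biaryl dialkylphosphine is chosen for the doubly ortho-substituted aryl bromide, and the aldehyde and silyl ethers are inert under these conditions.

Step 7
Reactants: 9 the (Z)-1,1-diarylpropene aldehyde from step 6
Product: 10 the (Z,Z)-vinyl iodide in which the CHO of 9 has become CH=C(I)CH3 with iodine cis to the arene
Conditions: [Ph3PCH2CH3]I, n-BuLi, THF, rt; I2, −78 °C; NaN(SiMe3)2, −20 °C; then 9, −78 °C to rt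
Reagents that add atoms: ethyltriphenylphosphonium iodide, CC[P+](c1ccccc1)(c1ccccc1)c1ccccc1.[I-]; iodine, II
Why: Wittig olefination with an alpha-iodo ylide (Stork–Zhao type); the non-stabilised ylide reacts under kinetic control and should place iodine cis to the arene, the geometry required for ring closure.

Step 8
Reactants: 10 the (Z,Z)-vinyl iodide from step 7
Product: 13 (1S,2S)-1-[3,5-dimethoxy-4-(triisopropylsilyloxy)phenyl]-6,8-dimethoxy-2,3-dimethyl-7-(triisopropylsilyloxy)-1,2-dihydronaphthalene (1,2-cis), via vinyllithium 11 (not isolated), via benzhydryllithium 12 (not isolated)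
Conditions: sparteine (the enantiomer that gives (1S,2S)-13), t-BuLi (2 equiv), toluene–Et2O, −78 °C to −40 °C; then MeOH, −78 °C
Reagents that add atoms: none
Why: Proposed new method: iodine–lithium exchange at C3 gives a (Z)-vinyllithium whose C–Li bond points at the neighbouring 1,1-diarylalkene, and syn-carbolithiation then joins C3 to C2 and transfers lithium to C1, whose benzhydryl-type anion is protonated by methanol. The closest known reaction types are the sparteine-mediated asymmetric intramolecular carbolithiation of aryllithiums onto alkenes and the sparteine-mediated addition of organolithiums to beta-methylstyrenes; a vinyllithium combined with a 1,1-diarylalkene acceptor in this ring size has not been shown. The one ring that is closed, the carbocycle C1–C2–C3–C4–C4a–C8a, forms in a 6-endo-trig mode. C2 is set in the C–C bond formation by the diamine-bound lithium, which differentiates the two faces of the trisubstituted alkene, and C1 is set in the quench, the proton entering anti to the pseudoaxial C2 methyl group so that aryl and methyl end up cis. The step needs regioselectivity for C2 over C1 and addition faster than proton abstraction from the allylic methyl group; the first is secured because only attack at C2 leaves the charge on doubly benzylic C1, the second by intramolecular delivery of C3, held ortho on ring B, and by the low temperature.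

Step 9
Reactants: 13 the (1S,2S)-bis(triisopropylsilyl) ether from step 8
Product: 14 4-[(1S,2S)-7-hydroxy-6,8-dimethoxy-2,3-dimethyl-1,2-dihydronaphthalen-1-yl]-2,6-dimethoxyphenol (target, 1,2-cis)
Conditions: Bu4NF, AcOH, THF, 0 °C
Reagents that add atoms: none
Why: fluoride cleavage of aryl silyl ethers; acetic acid buffers the phenoxides so that the electron-rich dihydronaphthalene is not exposed to base and air or to strong acid, and neither stereocentre is touched.

**Compound list**

1 | syringaldehyde (4-hydroxy-3,5-dimethoxybenzaldehyde) | COc1cc(C=O)cc(OC)c1O | starting material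
2 | 3,5-dimethoxy-4-(triisopropylsilyloxy)benzaldehyde | COc1cc(C=O)cc(OC)c1O[Si](C(C)C)(C(C)C)C(C)C | intermediate
3 | 2-bromo-3,5-dimethoxy-4-(triisopropylsilyloxy)benzaldehyde | COc1cc(C=O)c(Br)c(OC)c1O[Si](C(C)C)(C(C)C)C(C)C | intermediate
4 | propiosyringone (1-(4-hydroxy-3,5-dimethoxyphenyl)propan-1-one) | CCC(=O)c1cc(OC)c(O)c(OC)c1 | starting material
5 | 1-[3,5-dimethoxy-4-(triisopropylsilyloxy)phenyl]propan-1-one | CCC(=O)c1cc(OC)c(O[Si](C(C)C)(C(C)C)C(C)C)c(OC)c1 | intermediate
6 | lithium (Z)-enolate of 5 (not isolated) | C/C=C(\O[Li])c1cc(OC)c(O[Si](C(C)C)(C(C)C)C(C)C)c(OC)c1 | intermediate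
7 | (Z)-1-[3,5-dimethoxy-4-(triisopropylsilyloxy)phenyl]prop-1-en-1-yl trifluoromethanesulfonate | C/C=C(\OS(=O)(=O)C(F)(F)F)c1cc(OC)c(O[Si](C(C)C)(C(C)C)C(C)C)c(OC)c1 | intermediate
8 | 2-[(E)-1-[3,5-dimethoxy-4-(triisopropylsilyloxy)phenyl]prop-1-en-1-yl]-4,4,5,5-tetramethyl-1,3,2-dioxaborolane (boron cis to methyl) | C/C=C(\B1OC(C)(C)C(C)(C)O1)c1cc(OC)c(O[Si](C(C)C)(C(C)C)C(C)C)c(OC)c1 | intermediate
9 | 2-[(Z)-1-[3,5-dimethoxy-4-(triisopropylsilyloxy)phenyl]prop-1-en-1-yl]-3,5-dimethoxy-4-(triisopropylsilyloxy)benzaldehyde (methyl cis to the benzaldehyde ring) | C/C=C(\c1c(C=O)cc(OC)c(O[Si](C(C)C)(C(C)C)C(C)C)c1OC)c1cc(OC)c(O[Si](C(C)C)(C(C)C)C(C)C)c(OC)c1 | intermediate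
10 | (Z,Z)-vinyl iodide: CHO of 9 replaced by CH=C(I)CH3, iodine cis to the arene | C/C=C(\c1c(/C=C(\I)C)cc(OC)c(O[Si](C(C)C)(C(C)C)C(C)C)c1OC)c1cc(OC)c(O[Si](C(C)C)(C(C)C)C(C)C)c(OC)c1 | intermediate
11 | vinyllithium: iodine of 10 replaced by lithium, geometry retained (not isolated) | C/C=C(\c1c(/C=C(\[Li])C)cc(OC)c(O[Si](C(C)C)(C(C)C)C(C)C)c1OC)c1cc(OC)c(O[Si](C(C)C)(C(C)C)C(C)C)c(OC)c1 | intermediate
12 | benzhydryllithium: 1-lithio derivative of 13, C2 configured as in 13 (not isolated) | COc1cc(C2([Li])c3c(cc(OC)c(O[Si](C(C)C)(C(C)C)C(C)C)c3OC)C=C(C)[C@H]2C)cc(OC)c1O[Si](C(C)C)(C(C)C)C(C)C | intermediate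
13 | (1S,2S)-1-[3,5-dimethoxy-4-(triisopropylsilyloxy)phenyl]-6,8-dimethoxy-2,3-dimethyl-7-(triisopropylsilyloxy)-1,2-dihydronaphthalene | COc1cc([C@H]2c3c(cc(OC)c(O[Si](C(C)C)(C(C)C)C(C)C)c3OC)C=C(C)[C@H]2C)cc(OC)c1O[Si](C(C)C)(C(C)C)C(C)C | intermediate
14 | 4-[(1S,2S)-7-hydroxy-6,8-dimethoxy-2,3-dimethyl-1,2-dihydronaphthalen-1-yl]-2,6-dimethoxyphenol | COc1cc([C@H]2c3c(cc(OC)c(O)c3OC)C=C(C)[C@H]2C)cc(OC)c1O | target

**Step count and risks**

Total steps: 9. Longest linear sequence: 7 steps (from 4 through steps 3, 4, 5, 6, 7, 8, 9); the other branch from 1 has 6.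

Steps most likely to fail:

1. Step 8 (proposed new method). What may go wrong: proton transfer from the allylic methyl group or from the ether solvent to the vinyllithium before the C–C bond forms; insufficient discrimination of the two alkene faces by the diamine-bound lithium; protonation of the benzhydryl anion on both faces. Fallback with known chemistry, setting out from 10: tin hydride radical cyclisation (Bu3SnH, azobisisobutyronitrile, benzene, 80 °C, slow addition). The vinyl radical at C3 should add 6-endo to C2 because this gives the diaryl-stabilised radical at C1, and hydrogen transfer from Bu3SnH anti to the C2 methyl group should give the 1,2-cis compound as a racemate, that is 13 together with the (1R,2R)-enantiomer of 13 F1. The enantiomers are separated by preparative chromatography on a chiral stationary phase, and the route is rejoined at 13.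

2. Step 6. What may go wrong: slow transmetalation at the doubly ortho-substituted arylpalladium bromide, competing protodeboronation of 8, and erosion of alkene geometry. Fallback, setting out from 3 and using ketone 5: conversion of 3 into the dimethyl acetal of 3 F2 (HC(OMe)3, TsOH, MeOH); bromine–lithium exchange (n-BuLi, THF, −78 °C) to the aryllithium F3; addition to 5 in the presence of CeCl3 to limit enolisation, giving the tertiary diaryl carbinol F4; then TsOH in wet acetone, which should dehydrate the carbinol and hydrolyse the acetal to 9 together with the (E)-isomer of 9 F5, removed by chromatography. The route is rejoined at 9.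

3. Step 7. What may go wrong: low Z/E selectivity and slow addition of the iodo-ylide to the hindered aldehyde, or decomposition of the ylide before it reacts. Fallback, setting out from 9: Corey–Fuchs olefination (CBr4, PPh3, CH2Cl2, 0 °C) to the 1,1-dibromoalkene F6; palladium-catalysed trans-selective monomethylation (Me2Zn, PdCl2(DPEphos), THF), which should replace the bromine trans to the arene and give the (Z)-vinyl bromide F7. Bromine–lithium exchange of F7 with t-BuLi under the conditions of step 8 gives vinyllithium 11, where the route is rejoined.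

**Further compounds**

F1 | step 8 | (1R,2R)-enantiomer of 13 | COc1cc([C@@H]2c3c(cc(OC)c(O[Si](C(C)C)(C(C)C)C(C)C)c3OC)C=C(C)[C@@H]2C)cc(OC)c1O[Si](C(C)C)(C(C)C)C(C)C
F2 | step 6 | dimethyl acetal of 3 (2-bromo-1-(dimethoxymethyl)-3,5-dimethoxy-4-(triisopropylsilyloxy)benzene) | COc1cc(C(OC)OC)c(Br)c(OC)c1O[Si](C(C)C)(C(C)C)C(C)C
F3 | step 6 | aryllithium from F2 (lithium in place of bromine) | COc1cc(C(OC)OC)c([Li])c(OC)c1O[Si](C(C)C)(C(C)C)C(C)C
F4 | step 6 | racemic tertiary carbinol, 1-[2-(dimethoxymethyl)-4,6-dimethoxy-5-(triisopropylsilyloxy)phenyl]-1-[3,5-dimethoxy-4-(triisopropylsilyloxy)phenyl]propan-1-ol | CCC(O)(c1c(C(OC)OC)cc(OC)c(O[Si](C(C)C)(C(C)C)C(C)C)c1OC)c1cc(OC)c(O[Si](C(C)C)(C(C)C)C(C)C)c(OC)c1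
F5 | step 6 | (E)-isomer of 9 (propenyl methyl trans to the benzaldehyde ring) | C/C=C(/c1c(C=O)cc(OC)c(O[Si](C(C)C)(C(C)C)C(C)C)c1OC)c1cc(OC)c(O[Si](C(C)C)(C(C)C)C(C)C)c(OC)c1
F6 | step 7 | 1,1-dibromoalkene: CHO of 9 replaced by CH=CBr2 | C/C=C(\c1c(C=C(Br)Br)cc(OC)c(O[Si](C(C)C)(C(C)C)C(C)C)c1OC)c1cc(OC)c(O[Si](C(C)C)(C(C)C)C(C)C)c(OC)c1
F7 | step 7 | (Z)-vinyl bromide: bromine analogue of 10, bromine cis to the arene | C/C=C(\c1c(/C=C(\Br)C)cc(OC)c(O[Si](C(C)C)(C(C)C)C(C)C)c1OC)c1cc(OC)c(O[Si](C(C)C)(C(C)C)C(C)C)c(OC)c1
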